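**Plan**

1. Retrosynthesis: cut the C8 ester (side chain from (R)-3-bromo-2-hydroxy-2-methylpropanoic acid), then the lactone C12–O6 bond and the C6–C7 ring bond (allylation of a C6 aldehyde by a C7=C11 allylic bromide), then the furanone at C1–C2 and O–C10.
2. Enabling feature: O8 lies gamma to the C1 carbonyl (C1–C10–C9–C8–O8), so C1, C10, C9, C8 and O8 are carried as a 5-membered bromolactone that is not in the target. This temporary ring fixes C10 and is cleaved by the C2 enolate in the key step, which frees the 8-hydroxyl.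
3. Forward order of rings: furanone first (ketone 4 carrying C2–C6 plus bromolactone 8 carrying C1 and C7–C10), then C7 is grown into the allylic bromide and C6 unmasked, then CrCl2 closes the 10-membered carbocycle and the cis-fused methylene lactone follows by lactonisation; the ester is attached last.
4. Stereochemistry: C4 from an Evans allylation; C8 from (S)-5-(hydroxymethyl)oxolan-2-one; C10 by inversion of a bromide set anti to the C8 substituent on the temporary lactone; C6 and C7 in the ring closure (chair transition state, allylic strain at C8); side-chain carbinol from the chiral pool.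

Key step: step 7

Remark: germacrane numbering is used (C1 ketone, C2=C3, C4 with methyl C15, O6 lactone oxygen, C8 ester oxygen, C10 with methyl C14 and the furanone oxygen, C11=C13 methylene, C12 lactone carbonyl). The given SMILES is read as 4S,6S,7S,8S,10S,2'S with a cis-fused lactone (H6 and H7 syn).

**Route**

Step 1
Reactants: 1 (R)-4-benzyl-3-propanoyl-1,3-oxazolidin-2-one
Product: 2 (R)-4-benzyl-3-[(S)-2-methylpent-4-enoyl]-1,3-oxazolidin-2-one
Conditions: NaN(SiMe3)2, THF, −78 °C; allyl iodide, −78 → −40 °C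
Reagents that add atoms: allyl iodide, C=CCI
Why: Evans alkylation, in which the chelated Z-sodium enolate is allylated on the face opposite the benzyl group, so the (R)-auxiliary should set the (S) centre that becomes C4.

Step 2
Reactants: 2 (R)-4-benzyl-3-[(S)-2-methylpent-4-enoyl]-1,3-oxazolidin-2-one
Product: 3 (S)-N-methoxy-N,2-dimethylpent-4-enamide
Conditions: MeNHOMe·HCl, AlMe3, CH2Cl2, 0 → 23 °C
Reagents that add atoms: N,O-dimethylhydroxylamine hydrochloride, CNOC.Cl
Why: aluminium amide aminolysis of the exocyclic imide carbonyl should give the Weinreb amide without touching the alpha centre and releases the auxiliary.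

Step 3
Reactants: 3 (S)-N-methoxy-N,2-dimethylpent-4-enamide
Product: 4 (S)-3-methylhex-5-en-2-one
Conditions: MeMgBr, THF, 0 °C; aq. NH4Cl
Reagents that add atoms: methylmagnesium bromide, C[Mg]Br
Why: Weinreb ketone synthesis, in which the chelated tetrahedral adduct prevents over-addition; the methyl group introduced is C2 and the terminal alkene masks the C6 aldehyde.

Step 4
Reactants: 5 (S)-5-(hydroxymethyl)oxolan-2-one
Product: 6 (S)-5-[(trityloxy)methyl]oxolan-2-one
Conditions: TrCl, pyridine, DMAP (cat.), CH2Cl2, 23 °C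
Reagents that add atoms: trityl chloride, ClC(c1ccccc1)(c1ccccc1)c1ccccc1
Why: tritylation of the primary hydroxyl installs the bulky group that shields one face of the lactone enolate in steps 5 and 6; the carbinol carbon is C8 and the oxymethyl carbon is C7.

Step 5
Reactants: 6 (S)-5-[(trityloxy)methyl]oxolan-2-one
Product: 7 (3R,5S)-3-methyl-5-[(trityloxy)methyl]oxolan-2-one (methyl trans to the trityloxymethyl group)
Conditions: LiN(iPr)2, THF, −78 °C; MeI
Reagents that add atoms: iodomethane, CI
Why: lactone enolate alkylation anti to the trityloxymethyl group introduces methyl C14; the configuration of this centre is erased in step 6, so only clean monoalkylation is required.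

Step 6
Reactants: 7 (3R,5S)-3-methyl-5-[(trityloxy)methyl]oxolan-2-one
Product: 8 (3R,5S)-3-bromo-3-methyl-5-[(trityloxy)methyl]oxolan-2-one (bromine trans and methyl cis to the trityloxymethyl group)
Conditions: LiN(iPr)2, THF, −78 °C; BrCCl2CCl2Br, −78 °C
Reagents that add atoms: 1,2-dibromo-1,1,2,2-tetrachloroethane, BrC(Cl)(Cl)C(Cl)(Cl)Br
Why: electrophilic bromination of the lactone enolate should again occur anti to the C8 substituent, so introducing methyl before bromine places bromine trans and fixes the quaternary C10 as the (R)-bromide.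

Step 7
Reactants: 4 (S)-3-methylhex-5-en-2-one; 8 (3R,5S)-3-bromo-3-methyl-5-[(trityloxy)methyl]oxolan-2-one
Product: 10 (S)-2-[(S)-2-hydroxy-3-(trityloxy)propyl]-2-methyl-5-[(S)-pent-4-en-2-yl]furan-3(2H)-one, via open-chain bromo diketone 9 (not isolated)
Conditions: 4 (1.1 equiv), LiN(iPr)2 (1.1 equiv), THF, −78 °C; then 8, −78 → 0 °C; AcOH quench
Reagents that add atoms: none
Why: Proposed new method: the kinetic lithium enolate of 4 (deprotonation at the unhindered C2 methyl, not at the tertiary C4–H) should add to the bromine-activated lactone carbonyl C1 of 8, the lactolate should collapse with expulsion of the C8 alkoxide (cleaving the temporary ring), this alkoxide should deprotonate the new 1,3-diketone 9, and the C3 enolate oxygen should then displace the tertiary bromide at C10. The closest known reaction types are the acylation of ketone enolates by lactones and the annulation of 1,3-dicarbonyl enolates with 2-bromoacyl halides to 3(2H)-furanones, which passes through the same kind of 4-bromo-1,3-diketone. The furanone ring closes by O-alkylation in the 5-exo-tet mode. C10 is the only new stereocentre and is set by backside displacement, so the (R)-bromide fixed on the temporary lactone becomes the (S)-ether; ionisation is disfavoured because the cation would sit next to the C1 carbonyl. The step needs C-acylation to outrun bromine transfer to the enolate and dehydrobromination, and O- to beat C-alkylation in the closure: the tertiary bromide resists direct intermolecular substitution, the 5-membered O-closure is favoured over a 3-membered C-closure, and no strong base remains once bromide is released, which protects the epimerisable C4 centre.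

Step 8
Reactants: 10 (S)-2-[(S)-2-hydroxy-3-(trityloxy)propyl]-2-methyl-5-[(S)-pent-4-en-2-yl]furan-3(2H)-one
Product: 11 (S)-2-[(S)-2-(tert-butyldimethylsilyloxy)-3-(trityloxy)propyl]-2-methyl-5-[(S)-pent-4-en-2-yl]furan-3(2H)-one
Conditions: TBSOTf, 2,6-lutidine, CH2Cl2, −78 → 0 °C
Reagents that add atoms: tert-butyldimethylsilyl triflate, CC(C)(C)[Si](C)(C)OS(=O)(=O)C(F)(F)F
Why: silyl triflate silylation of the hindered secondary 8-hydroxyl; a silyl ether is chosen because an acyloxy group at C8 would be prone to 1,4-elimination from the allylmetal of step 14.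

Step 9
Reactants: 11 (S)-2-[(S)-2-(tert-butyldimethylsilyloxy)-3-(trityloxy)propyl]-2-methyl-5-[(S)-pent-4-en-2-yl]furan-3(2H)-one
Product: 12 (S)-2-[(S)-2-(tert-butyldimethylsilyloxy)-3-hydroxypropyl]-2-methyl-5-[(S)-pent-4-en-2-yl]furan-3(2H)-one
Conditions: p-TsOH·H2O (cat.), MeOH/CH2Cl2, 0 °C
Reagents that add atoms: none
Why: acid-catalysed methanolysis of the trityl ether through the trityl cation should be faster than cleavage of the hindered secondary silyl ether.

Step 10
Reactants: 12 (S)-2-[(S)-2-(tert-butyldimethylsilyloxy)-3-hydroxypropyl]-2-methyl-5-[(S)-pent-4-en-2-yl]furan-3(2H)-one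
Product: 13 (S)-2-(tert-butyldimethylsilyloxy)-3-{(S)-2-methyl-3-oxo-5-[(S)-pent-4-en-2-yl]-2,3-dihydrofuran-2-yl}propanal
Conditions: Dess–Martin periodinane, NaHCO3, CH2Cl2, 0 → 23 °C
Reagents that add atoms: none
Why: buffered Dess–Martin oxidation should give the alpha-silyloxy aldehyde (C7) without epimerising C8; the aldehyde is used crude.

Step 11
Reactants: 13 (S)-2-(tert-butyldimethylsilyloxy)-3-{(S)-2-methyl-3-oxo-5-[(S)-pent-4-en-2-yl]-2,3-dihydrofuran-2-yl}propanal
Product: 14 methyl (4S)-4-(tert-butyldimethylsilyloxy)-3-hydroxy-2-methylidene-5-{(S)-2-methyl-3-oxo-5-[(S)-pent-4-en-2-yl]-2,3-dihydrofuran-2-yl}pentanoate (both epimers at the new carbinol C7, used together)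
Conditions: methyl acrylate (excess), DABCO, MeOH, 23 °C
Reagents that add atoms: methyl acrylate, C=CC(=O)OC
Why: Morita–Baylis–Hillman reaction of an alpha-oxygenated (activated) aldehyde introduces C11–C13; the new carbinol centre need not be controlled because C7 becomes trigonal in step 12.

Step 12
Reactants: 14 methyl (4S)-4-(tert-butyldimethylsilyloxy)-3-hydroxy-2-methylidene-5-{(S)-2-methyl-3-oxo-5-[(S)-pent-4-en-2-yl]-2,3-dihydrofuran-2-yl}pentanoate
Product: 15 methyl (Z,4S)-2-(bromomethyl)-4-(tert-butyldimethylsilyloxy)-5-{(S)-2-methyl-3-oxo-5-[(S)-pent-4-en-2-yl]-2,3-dihydrofuran-2-yl}pent-2-enoate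
Conditions: NBS, Me2S, CH2Cl2, −20 → 23 °C
Reagents that add atoms: N-bromosuccinimide, O=C1CCC(=O)N1Br
Why: Corey–Kim-type activation of the allylic alcohol followed by SN2' attack of bromide should give the conjugated 2-(bromomethyl)enoate in its favoured Z geometry (C8 cis to CH2Br), both C7 epimers converging.

Step 13
Reactants: 15 methyl (Z,4S)-2-(bromomethyl)-4-(tert-butyldimethylsilyloxy)-5-{(S)-2-methyl-3-oxo-5-[(S)-pent-4-en-2-yl]-2,3-dihydrofuran-2-yl}pent-2-enoate
Product: 16 methyl (Z,4S)-2-(bromomethyl)-4-(tert-butyldimethylsilyloxy)-5-{(S)-2-methyl-3-oxo-5-[(S)-4-oxobutan-2-yl]-2,3-dihydrofuran-2-yl}pent-2-enoate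
Conditions: OsO4 (cat.), NaIO4, 2,6-lutidine, dioxane/H2O, 23 °C
Reagents that add atoms: osmium tetroxide, O=[Os](=O)(=O)=O; sodium periodate, [Na+].[O-]I(=O)(=O)=O
Why: Lemieux–Johnson cleavage, in which OsO4 should select the unhindered monosubstituted alkene over the electron-poor trisubstituted enoate and the push–pull furanone alkene, unmasks the C6 aldehyde.

Step 14
Reactants: 16 methyl (Z,4S)-2-(bromomethyl)-4-(tert-butyldimethylsilyloxy)-5-{(S)-2-methyl-3-oxo-5-[(S)-4-oxobutan-2-yl]-2,3-dihydrofuran-2-yl}pent-2-enoate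
Product: 18 8-O-(tert-butyldimethylsilyl)-8-hydroxy-1-oxo-3,10-epoxygermacra-2,11(13)-dien-12,6-olide (4S,6S,7S,8S,10S; cis-fused lactone), via hydroxy ester 17 (not isolated)
Conditions: CrCl2 (excess), THF/DMF, slow addition, 0.002 M, 23 °C; then p-TsOH·H2O (cat.), CH2Cl2, 23 °C
Reagents that add atoms: none
Why: Nozaki–Hiyama–Kishi-type (Barbier) allylation, a reaction type that has closed 10-membered germacranolide carbocycles from 2-(bromomethyl)enoates: the allylchromium formed at C13 should add through C7 to the C6 aldehyde (far more electrophilic than the hindered vinylogous-ester carbonyl C1) in a chair transition state with the Z-disposed C8 substituent axial, giving the syn adduct 17 and hence the cis-fused lactone (6S), while C7 (7S) is set by allylic 1,3-strain, which holds the C8 hydrogen in the alkene plane so that the aldehyde, tethered through C9, reaches the face syn to C9 and anti to the silyloxy group.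

Step 15
Reactants: 18 8-O-(tert-butyldimethylsilyl)-8-hydroxy-1-oxo-3,10-epoxygermacra-2,11(13)-dien-12,6-olide
Product: 19 8-hydroxy-1-oxo-3,10-epoxygermacra-2,11(13)-dien-12,6-olide (spatial arrangement at C4, C6, C7, C8 and C10 as in 27)
Conditions: HF·pyridine, pyridine/THF, 0 → 23 °C
Reagents that add atoms: none
Why: buffered fluoride cleavage of the silyl ether avoids the alkoxide that could translactonise from O6 to O8 and leaves the methylene lactone and the furanone untouched.

Step 16
Reactants: 20 (R)-3-bromo-2-hydroxy-2-methylpropanoic acid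
Product: 22 (S)-2,3-dihydroxy-2-methylpropanoic acid, via glycidic acid 21 (not isolated)
Conditions: NaOH, H2O, 80 °C; then HCl to pH 2
Reagents that add atoms: sodium hydroxide, [Na+].[OH-]
Why: intramolecular Williamson closure to the glycidate and hydroxide opening at the unsubstituted CH2 carbon never touch the tertiary centre, so its arrangement is retained and only the descriptor changes from R to S.

Step 17
Reactants: 22 (S)-2,3-dihydroxy-2-methylpropanoic acid
Product: 23 methyl (S)-2,2,4-trimethyl-1,3-dioxolane-4-carboxylate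
Conditions: 2,2-dimethoxypropane, MeOH, p-TsOH·H2O (cat.), 50 °C
Reagents that add atoms: 2,2-dimethoxypropane, COC(C)(C)OC; methanol, CO
Why: Fischer esterification and transacetalisation in one pot protect the acid and the 1,2-diol without affecting the quaternary centre.

Step 18
Reactants: 23 methyl (S)-2,2,4-trimethyl-1,3-dioxolane-4-carboxylate
Product: 24 (S)-2,2,4-trimethyl-1,3-dioxolane-4-carboxylic acid
Conditions: LiOH, THF/H2O, 23 °C; then 1 M HCl to pH 3, 0 °C
Reagents that add atoms: lithium hydroxide, [Li+].[OH-]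
Why: saponification of the methyl ester under conditions in which the acetonide and the non-enolisable quaternary centre are stable.

Step 19
Reactants: 24 (S)-2,2,4-trimethyl-1,3-dioxolane-4-carboxylic acid; 19 8-hydroxy-1-oxo-3,10-epoxygermacra-2,11(13)-dien-12,6-olide
Product: 26 8-O-[(S)-2,2,4-trimethyl-1,3-dioxolane-4-carbonyl] derivative of 19 (acetonide of the target), via mixed anhydride 25 (not isolated)
Conditions: 2,4,6-trichlorobenzoyl chloride, Et3N, THF, 23 °C; then 19, DMAP, toluene, 23 °C
Reagents that add atoms: none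
Why: Yamaguchi esterification, suited to a hindered secondary alcohol and an alpha-quaternary acid, acylates O8 with retention at C8 and at the side-chain centre.

Step 20
Reactants: 26 acetonide of the target
Product: 27 target, 8-O-[(S)-2,3-dihydroxy-2-methylpropanoyl]-8-hydroxy-1-oxo-3,10-epoxygermacra-2,11(13)-dien-12,6-olide (4S,6S,7S,8S,10S)
Conditions: TFA/H2O (9:1), 0 °C
Reagents that add atoms: none
Why: acid hydrolysis of the isopropylidene acetal releases the diol; the ester, the furanone and the methylene lactone should tolerate brief aqueous acid.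

**Compound list**

1 | (R)-4-benzyl-3-propanoyl-1,3-oxazolidin-2-one | CCC(=O)N1[C@H](Cc2ccccc2)COC1=O | starting material
2 | (R)-4-benzyl-3-[(S)-2-methylpent-4-enoyl]-1,3-oxazolidin-2-one | C=CC[C@H](C)C(=O)N1[C@H](Cc2ccccc2)COC1=O | intermediate
3 | (S)-N-methoxy-N,2-dimethylpent-4-enamide | C=CC[C@H](C)C(=O)N(C)OC | intermediate
4 | (S)-3-methylhex-5-en-2-one | C=CC[C@H](C)C(C)=O | intermediate
5 | (S)-5-(hydroxymethyl)oxolan-2-one | O=C1CC[C@@H](CO)O1 | starting material
6 | (S)-5-[(trityloxy)methyl]oxolan-2-one | O=C1CC[C@@H](COC(c2ccccc2)(c2ccccc2)c2ccccc2)O1 | intermediate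
7 | (3R,5S)-3-methyl-5-[(trityloxy)methyl]oxolan-2-one | O=C1[C@H](C)C[C@@H](COC(c2ccccc2)(c2ccccc2)c2ccccc2)O1 | intermediate
8 | (3R,5S)-3-bromo-3-methyl-5-[(trityloxy)methyl]oxolan-2-one | O=C1[C@@](Br)(C)C[C@@H](COC(c2ccccc2)(c2ccccc2)c2ccccc2)O1 | intermediate
9 | (4S,8R,10S)-8-bromo-10-hydroxy-4,8-dimethyl-11-(trityloxy)undec-1-ene-5,7-dione | C=CC[C@H](C)C(=O)CC(=O)[C@@](Br)(C)C[C@H](O)COC(c1ccccc1)(c1ccccc1)c1ccccc1 | intermediate
10 | (S)-2-[(S)-2-hydroxy-3-(trityloxy)propyl]-2-methyl-5-[(S)-pent-4-en-2-yl]furan-3(2H)-one | C=CC[C@H](C)C1=CC(=O)[C@](C)(C[C@H](O)COC(c2ccccc2)(c2ccccc2)c2ccccc2)O1 | intermediate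
11 | (S)-2-[(S)-2-(tert-butyldimethylsilyloxy)-3-(trityloxy)propyl]-2-methyl-5-[(S)-pent-4-en-2-yl]furan-3(2H)-one | C=CC[C@H](C)C1=CC(=O)[C@](C)(C[C@H](O[Si](C)(C)C(C)(C)C)COC(c2ccccc2)(c2ccccc2)c2ccccc2)O1 | intermediate
12 | (S)-2-[(S)-2-(tert-butyldimethylsilyloxy)-3-hydroxypropyl]-2-methyl-5-[(S)-pent-4-en-2-yl]furan-3(2H)-one | C=CC[C@H](C)C1=CC(=O)[C@](C)(C[C@H](O[Si](C)(C)C(C)(C)C)CO)O1 | intermediate
13 | (S)-2-(tert-butyldimethylsilyloxy)-3-{(S)-2-methyl-3-oxo-5-[(S)-pent-4-en-2-yl]-2,3-dihydrofuran-2-yl}propanal | C=CC[C@H](C)C1=CC(=O)[C@](C)(C[C@H](O[Si](C)(C)C(C)(C)C)C=O)O1 | intermediate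
14 | methyl (4S)-4-(tert-butyldimethylsilyloxy)-3-hydroxy-2-methylidene-5-{(S)-2-methyl-3-oxo-5-[(S)-pent-4-en-2-yl]-2,3-dihydrofuran-2-yl}pentanoate (C3 epimers) | C=CC[C@H](C)C1=CC(=O)[C@](C)(C[C@H](O[Si](C)(C)C(C)(C)C)C(O)C(=C)C(=O)OC)O1 | intermediate
15 | methyl (Z,4S)-2-(bromomethyl)-4-(tert-butyldimethylsilyloxy)-5-{(S)-2-methyl-3-oxo-5-[(S)-pent-4-en-2-yl]-2,3-dihydrofuran-2-yl}pent-2-enoate | C=CC[C@H](C)C1=CC(=O)[C@](C)(C[C@H](O[Si](C)(C)C(C)(C)C)/C=C(\CBr)C(=O)OC)O1 | intermediate
16 | methyl (Z,4S)-2-(bromomethyl)-4-(tert-butyldimethylsilyloxy)-5-{(S)-2-methyl-3-oxo-5-[(S)-4-oxobutan-2-yl]-2,3-dihydrofuran-2-yl}pent-2-enoate | O=CC[C@H](C)C1=CC(=O)[C@](C)(C[C@H](O[Si](C)(C)C(C)(C)C)/C=C(\CBr)C(=O)OC)O1 | intermediate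
17 | methyl 2-[(4S,6S,7S,8S,10S)-8-(tert-butyldimethylsilyloxy)-6-hydroxy-4,10-dimethyl-1-oxo-3,10-epoxycyclodec-2-en-7-yl]prop-2-enoate (germacrane numbering) | C=C(C(=O)OC)[C@H]1[C@@H](O)C[C@H](C)C2=CC(=O)[C@](C)(C[C@@H]1O[Si](C)(C)C(C)(C)C)O2 | intermediate
18 | 8-O-(tert-butyldimethylsilyl)-8-hydroxy-1-oxo-3,10-epoxygermacra-2,11(13)-dien-12,6-olide (4S,6S,7S,8S,10S) | C=C1C(=O)O[C@H]2C[C@H](C)C3=CC(=O)[C@](C)(C[C@H](O[Si](C)(C)C(C)(C)C)[C@@H]12)O3 | intermediate
19 | 8-hydroxy-1-oxo-3,10-epoxygermacra-2,11(13)-dien-12,6-olide (arrangement as in 27) | C=C1C(=O)O[C@H]2C[C@H](C)C3=CC(=O)[C@](C)(C[C@H](O)[C@@H]12)O3 | intermediate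
20 | (R)-3-bromo-2-hydroxy-2-methylpropanoic acid | C[C@](O)(CBr)C(=O)O | starting material
21 | (S)-2-methyloxirane-2-carboxylic acid | C[C@]1(CO1)C(=O)O | intermediate
22 | (S)-2,3-dihydroxy-2-methylpropanoic acid | C[C@](O)(CO)C(=O)O | intermediate
23 | methyl (S)-2,2,4-trimethyl-1,3-dioxolane-4-carboxylate | COC(=O)[C@@]1(C)OC(C)(C)OC1 | intermediate
24 | (S)-2,2,4-trimethyl-1,3-dioxolane-4-carboxylic acid | OC(=O)[C@@]1(C)OC(C)(C)OC1 | intermediate
25 | (S)-2,2,4-trimethyl-1,3-dioxolane-4-carboxylic 2,4,6-trichlorobenzoic anhydride | O=C(OC(=O)c1c(Cl)cc(Cl)cc1Cl)[C@@]1(C)OC(C)(C)OC1 | intermediate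
26 | 8-O-[(S)-2,2,4-trimethyl-1,3-dioxolane-4-carbonyl]-8-hydroxy-1-oxo-3,10-epoxygermacra-2,11(13)-dien-12,6-olide | C=C1C(=O)O[C@H]2C[C@H](C)C3=CC(=O)[C@](C)(C[C@H](OC(=O)[C@@]4(C)OC(C)(C)OC4)[C@@H]12)O3 | intermediate
27 | 8-O-[(S)-2,3-dihydroxy-2-methylpropanoyl]-8-hydroxy-1-oxo-3,10-epoxygermacra-2,11(13)-dien-12,6-olide (4S,6S,7S,8S,10S) | C=C1C(=O)O[C@H]2C[C@H](C)C3=CC(=O)[C@](C)(C[C@H](OC(=O)[C@@](C)(O)CO)[C@@H]12)O3 | target

**Step count and risks**

Total step count: 20. Longest linear sequence: 14 steps (steps 1–3 or 4–6, then 7–15, 19 and 20).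

Steps most likely to fail:

1. Step 7 (proposed new method). What may go wrong: transfer of bromine from the tertiary bromide to the enolate, dehydrobromination of the lactone by the enolate, or ionisation at C10 before ring closure with loss of the lactone-derived configuration. Fallback, using known chemistry and forming O–C3 by cyclodehydration instead of O–C10 by substitution: setting out from 6, the lithium enolate is hydroxylated with 2-(phenylsulfonyl)-3-phenyloxaziridine anti to the trityloxymethyl group to give the hydroxy lactone F1, which is silylated (Et3SiCl, imidazole) to the silyl ether F2 and methylated (LiN(iPr)2; MeI), again anti, to the 3-methyl-3-silyloxy lactone F3 with oxygen cis to the C8 substituent. Claisen acylation of the lithium enolate of 4 by F3 gives the silyloxy diketone F4. Aqueous HCl in THF then removes the silyl group, closes the hemiketal onto C3 and dehydrates to the furanone, with expected loss of the trityl group, to give the furanone diol F5. Selective tritylation of the primary hydroxyl (TrCl, pyridine) comes back to 10.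

2. Step 14. What may go wrong: oligomerisation at the concentration needed for a strained 10-membered ring, addition of the allylmetal to the C1 ketone with closure of a 5-membered carbocycle, or approach to the wrong face of C7. Fallback, in which the nucleophile is generated catalytically from a stable allylic acetate instead of by stoichiometric reduction of the labile bromide: setting out from 14, acetylation (Ac2O, DMAP) gives the acetate F6, Lemieux–Johnson cleavage gives the aldehyde F7, and Pd(PPh3)4 with InI in THF forms a π-allyl complex of zerovalent palladium that is transmetalated to an allylindium species at low stationary concentration. This should add to the C6 aldehyde to give 17 and, after lactonisation, come back to 18.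

3. Step 11. What may go wrong: slow addition to the hindered aldehyde, with epimerisation at C8 or beta-elimination of the silyloxy group during prolonged exposure to the amine. Fallback, replacing the amine-catalysed process by addition of a preformed vinylmetal: setting out from 13, the vinylalane F8, made in the flask from methyl propiolate and (i-Bu)2AlH in THF/HMPA, is added to the aldehyde at low temperature and comes back to 14.

Further compounds
F1 | step 7 | (3R,5S)-3-hydroxy-5-[(trityloxy)methyl]oxolan-2-one | O=C1[C@H](O)C[C@@H](COC(c2ccccc2)(c2ccccc2)c2ccccc2)O1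
F2 | step 7 | (3R,5S)-3-(triethylsilyloxy)-5-[(trityloxy)methyl]oxolan-2-one | O=C1[C@H](O[Si](CC)(CC)CC)C[C@@H](COC(c2ccccc2)(c2ccccc2)c2ccccc2)O1
F3 | step 7 | 3-methyl-3-(triethylsilyloxy)-5-[(trityloxy)methyl]oxolan-2-one (methyl trans, silyloxy cis to the trityloxymethyl group) | O=C1[C@@](C)(O[Si](CC)(CC)CC)C[C@@H](COC(c2ccccc2)(c2ccccc2)c2ccccc2)O1
F4 | step 7 | 10-hydroxy-4,8-dimethyl-8-(triethylsilyloxy)-11-(trityloxy)undec-1-ene-5,7-dione | C=CC[C@H](C)C(=O)CC(=O)[C@@](C)(O[Si](CC)(CC)CC)C[C@H](O)COC(c1ccccc1)(c1ccccc1)c1ccccc1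
F5 | step 7 | (S)-2-[(S)-2,3-dihydroxypropyl]-2-methyl-5-[(S)-pent-4-en-2-yl]furan-3(2H)-one | C=CC[C@H](C)C1=CC(=O)[C@](C)(C[C@H](O)CO)O1
F6 | step 14 | methyl (4S)-3-acetoxy-4-(tert-butyldimethylsilyloxy)-2-methylidene-5-{(S)-2-methyl-3-oxo-5-[(S)-pent-4-en-2-yl]-2,3-dihydrofuran-2-yl}pentanoate | C=CC[C@H](C)C1=CC(=O)[C@](C)(C[C@H](O[Si](C)(C)C(C)(C)C)C(OC(C)=O)C(=C)C(=O)OC)O1
F7 | step 14 | methyl (4S)-3-acetoxy-4-(tert-butyldimethylsilyloxy)-2-methylidene-5-{(S)-2-methyl-3-oxo-5-[(S)-4-oxobutan-2-yl]-2,3-dihydrofuran-2-yl}pentanoate | O=CC[C@H](C)C1=CC(=O)[C@](C)(C[C@H](O[Si](C)(C)C(C)(C)C)C(OC(C)=O)C(=C)C(=O)OC)O1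
F8 | step 11 | methyl 2-(diisobutylalumanyl)prop-2-enoate | C=C(C(=O)OC)[Al](CC(C)C)CC(C)C
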